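The synthesis hinges on disconnecting the C5=C6 alkene of carbocycle B (C5–C10, eudesmane numbering). This trisubstituted alkene is exocyclic to ring A. Its two carbons connect to the cis-related C7 and C8 (the latter via C9–C10) of the γ-lactone. One ring-closing metathesis between a C7 vinyl group and a C5 methylidene group therefore closes ring B, expels ethene and leaves all eight stereocentres untouched. The precursor is a pentaene that already carries ring A, the lactone, the spiro dihydropyran and the elemane ring. Its spiro centre C11 comes from a biomimetic hetero-Diels–Alder reaction between a monocyclic α-methylene lactone and an elemane enal.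

Key step: step 18

Remark on numbering: C1–C15 is the eudesmanolide half (C12 lactone carbonyl, C13 former exocyclic methylene). C1'–C15' is the elemane half (C10' quaternary, C5' and C7' ring CH, C12' formyl carbon, C13' enal methylene).

Assumption: the sense of induction of the two chiral reagents is taken by analogy ((S)-phosphoric acid in step 8 to the Si face of 8, (S,S)-bromoborane in step 10 to the (2R,3R)-acid). If either proved opposite, the mirror-image reagent would be used and nothing else would change.

Step 1
Reactants: 1 2,6-dimethylcyclohexanone (commercial cis/trans mixture); 2 (S)-1-phenylethylamine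
Product: 3 2,6-dimethyl-N-[(1S)-1-phenylethyl]cyclohexan-1-imine (ring epimers undefined)
Conditions: TsOH·H2O (1 mol %), toluene, Dean–Stark trap, reflux
Reagents that add atoms: none
Why: Acid-catalysed imine condensation driven by azeotropic removal of water; the ring stereocentres need no control here because they equilibrate through the enamine tautomer in step 2.

Step 2
Reactants: 3 imine; 4 phenyl vinyl sulfone
Product: 6 (2R,6S)-2,6-dimethyl-2-[2-(phenylsulfonyl)ethyl]cyclohexan-1-one (methyl groups cis), via Michael adduct imine 5 (not isolated)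
Conditions: 4 (1.2 equiv), THF, 65 °C; then 20% aq AcOH, rt
Reagents that add atoms: water (O)
Why: Asymmetric Michael addition of a chiral imine through its secondary enamine tautomer (aza-ene-type transition state): the phenylethyl group shields one face and sets C10 as R, the C4 methyl group stands axial in the reacting enamine to avoid allylic strain with the N-substituent so that the sulfone enters anti to it, and because C4 epimerises through imine–enamine tautomerism both epimers of 3 should funnel into one adduct before mild hydrolysis frees the ketone.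

Step 3
Reactants: 6 keto sulfone
Product: 7 {2-[(1R,3S)-1,3-dimethyl-2-methylidenecyclohexyl]ethyl}sulfonylbenzene
Conditions: Cp2TiMe2 (3 equiv), toluene, 75 °C, dark
Reagents that add atoms: dimethyltitanocene ([CH3-].[CH3-].[Ti+4].c1cc[cH-]c1.c1cc[cH-]c1)
Why: Petasis methylenation olefinates the hindered ketone under non-basic conditions, so the epimerisable C4 centre should be kept and the sulfone is inert.

Step 4
Reactants: 7 methylidene sulfone
Product: 8 2-[(1R,3S)-1,3-dimethyl-2-methylidenecyclohexyl]acetaldehyde
Conditions: n-BuLi (1.05 equiv), THF, −78 °C; then Me3SiOOSiMe3, −78 °C to rt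
Reagents that add atoms: bis(trimethylsilyl) peroxide (C[Si](C)(C)OO[Si](C)(C)C)
Why: Oxidative desulfonylation of a lithiated primary sulfone with a silyl peroxide replaces the sulfonyl group by a carbonyl oxygen; no stereocentre is involved and the exocyclic alkene is inert.

Step 5
Reactants: 9 acrolein; 10 methyl acrylate
Product: 11 methyl 3-hydroxy-2-methylidenepent-4-enoate (racemic)
Conditions: DABCO (20 mol %), excess 10, neat, rt
Reagents that add atoms: none
Why: Morita–Baylis–Hillman reaction with 1,2-addition of the amine-derived acrylate enolate to acrolein; the racemic carbinol centre is erased in step 7.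

Step 6
Reactants: 11 allylic alcohol
Product: 12 methyl 3-acetoxy-2-methylidenepent-4-enoate
Conditions: Ac2O, pyridine, DMAP (2 mol %), CH2Cl2, 0 °C
Reagents that add atoms: acetic anhydride (CC(=O)OC(C)=O)
Why: DMAP-catalysed O-acetylation turns the hydroxyl group into a leaving group for the allylic substitution.

Step 7
Reactants: 12 acetate
Product: 13 methyl (2E)-2-[(4,4,5,5-tetramethyl-1,3,2-dioxaborolan-2-yl)methyl]penta-2,4-dienoate (vinyl cis to CH2B)
Conditions: B2pin2 (1.1 equiv), CuCl (10 mol %), KOAc (20 mol %), DMF, rt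
Reagents that add atoms: bis(pinacolato)diboron (CC1(C)OB(OC1(C)C)B1OC(C)(C)C(C)(C)O1)
Why: Copper-catalysed allylic borylation in the SN2' sense (boryl addition to the acrylate C=C, then loss of acetate) should give the preferred trisubstituted alkene with the vinyl group trans to the ester and therefore cis to CH2B.

Step 8
Reactants: 8 aldehyde; 13 allylboronate
Product: 15 (4R,5R)-5-{[(1R,3S)-1,3-dimethyl-2-methylidenecyclohexyl]methyl}-4-ethenyl-3-methylideneoxolan-2-one (cis lactone), via hydroxy ester 14 (not isolated)
Conditions: (S)-3,3'-bis(2,4,6-triisopropylphenyl)-1,1'-binaphthyl-2,2'-diyl hydrogen phosphate (10 mol %), 4 Å MS, toluene, −30 °C to rt; aq work-up; then PPTS (10 mol %), CH2Cl2, rt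
Reagents that add atoms: none
Why: Chiral-phosphoric-acid-catalysed allylboration followed by lactonisation: the closed chair transition state puts the vinyl group (cis to CH2B) axial and so gives the syn adduct (C7/C8 cis), while the (S)-acid directs attack to the Si face of 8 and sets C8 as R independently of the remote C10 centre.

Step 9
Reactants: 16 geraniol; 17 3-methylbut-3-enoic acid
Product: 18 (2E)-3,7-dimethylocta-2,6-dien-1-yl 3-methylbut-3-enoate
Conditions: DCC, DMAP (5 mol %), CH2Cl2, 0 °C
Reagents that add atoms: none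
Why: Steglich esterification at low temperature with little DMAP keeps the β,γ-double bond out of conjugation.

Step 10
Reactants: 18 geranyl ester
Product: 20 (2R,3R)-3-ethenyl-3,7-dimethyl-2-(prop-1-en-2-yl)oct-6-enoic acid, via boron ketene acetal 19 (not isolated)
Conditions: (4S,5S)-2-bromo-4,5-diphenyl-1,3-bis{[3,5-bis(trifluoromethyl)phenyl]sulfonyl}-1,3,2-diazaborolidine (1.2 equiv, prepared beforehand), Et3N, toluene/hexane, −78 °C, then −20 °C; aq work-up
Reagents that add atoms: none
Why: Enantioselective Ireland–Claisen rearrangement: soft enolisation in a non-polar medium should give 19 with the isopropenyl group cis to O-geranyl, the chair transition state on the (E)-alkene sets the C5'/C10' pair in the sense that places vinyl and isopropenyl trans in the later ring, and the C2-symmetric sulfonamide ligand selects the face.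

Step 11
Reactants: 20 acid
Product: 21 (2R,3R)-3-ethenyl-3,7-dimethyl-2-(prop-1-en-2-yl)oct-6-en-1-ol
Conditions: LiAlH4, Et2O, 0 °C to rt
Reagents that add atoms: none
Why: Hydride reduction of the carboxylic acid leaves the four isolated alkenes and both stereocentres untouched.

Step 12
Reactants: 21 alcohol
Product: 22 (2R,3R)-3-ethenyl-3,7-dimethyl-2-(prop-1-en-2-yl)oct-6-enal
Conditions: Dess–Martin periodinane, pyridine, CH2Cl2, 0 °C; used at once
Reagents that add atoms: none
Why: Buffered Dess–Martin oxidation is mild enough to avoid epimerisation at C5' and migration of the β,γ-double bond into conjugation.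

Step 13
Reactants: 22 aldehyde
Product: 23 (1R,2R,3R,6R)-3-ethenyl-3-methyl-2,6-di(prop-1-en-2-yl)cyclohexan-1-ol (OH and both isopropenyl groups equatorial)
Conditions: Me2AlCl (1.5 equiv), CH2Cl2, −78 to −20 °C
Reagents that add atoms: none
Why: Intramolecular carbonyl-ene reaction of the citronellal-to-isopulegol kind: the chair transition state with the C5' isopropenyl and C10' vinyl groups equatorial puts the new C7' isopropenyl group equatorial, hence cis to the C5' substituent and to the C10' methyl group.

Step 14
Reactants: 23 cyclohexanol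
Product: 24 O-[(1R,2R,3R,6R)-3-ethenyl-3-methyl-2,6-di(prop-1-en-2-yl)cyclohexyl] S-methyl carbonodithioate
Conditions: NaH, THF, 0 °C; CS2; then MeI, rt
Reagents that add atoms: carbon disulfide (S=C=S); iodomethane (CI)
Why: Xanthate formation by addition of the alkoxide to CS2 and S-methylation prepares the hindered secondary alcohol for radical deoxygenation.

Step 15
Reactants: 24 xanthate
Product: 25 (1R,2R,4S)-1-ethenyl-1-methyl-2,4-di(prop-1-en-2-yl)cyclohexane ((+)-β-elemene)
Conditions: Bu3SnH (3 equiv, 0.5 M), AIBN (10 mol %), toluene, 85 °C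
Reagents that add atoms: none
Why: Barton–McCombie deoxygenation; a high stannane concentration should trap the C6' radical before homoallyl/cyclopropylcarbinyl rearrangement, and the removed centre is not a stereocentre of the target.

Step 16
Reactants: 25 (+)-β-elemene
Product: 27 2-[(1S,3R,4R)-4-ethenyl-4-methyl-3-(prop-1-en-2-yl)cyclohexyl]prop-2-enal, via allylic alcohol 26 (not isolated)
Conditions: SeO2 (0.3 equiv), t-BuOOH (3 equiv), CH2Cl2, 0 °C to rt; filtration; then MnO2, CH2Cl2, rt
Reagents that add atoms: tert-butyl hydroperoxide (CC(C)(C)OO), oxygen passed on by selenium dioxide (O=[Se]=O)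
Why: Riley allylic oxidation (ene reaction, then [2,3]-shift) should pick the methyl group of the less hindered C7' isopropenyl group, the C5' one being shielded by the neighbouring quaternary C10', and MnO2 takes the allylic alcohol to the enal.

Step 17
Reactants: 15 α-methylene lactone; 27 enal
Product: 28 (3R,4S,5R)-3-{[(1R,3S)-1,3-dimethyl-2-methylidenecyclohexyl]methyl}-4-ethenyl-8-[(1S,3R,4R)-4-ethenyl-4-methyl-3-(prop-1-en-2-yl)cyclohexyl]-2,6-dioxaspiro[4.5]dec-7-en-1-one
Conditions: 15 (1.5 equiv), 27 added slowly, BHT (5 mol %), toluene (2 M), 120 °C, sealed tube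
Reagents that add atoms: none
Why: Thermal hetero-Diels–Alder reaction of a 2-substituted acrolein (1-oxadiene) with a 1,1-disubstituted acrylate-type alkene, with the regiochemistry of the thermal acrolein and methacrolein dimerisations (O to C11, C13' to C13); the diene adds to the face of C11=C13 opposite the cis C7 vinyl and C8 side chains, so the C11–O bond lies on the H7 face and C11 is set as R.

Step 18
Reactants: 28 pentaene
Product: 29 target CNP0175206.1
Conditions: second-generation Hoveyda–Grubbs catalyst, (H2IMes)Cl2Ru=CH(2-i-PrOC6H4) (10 mol %), toluene (1 mM), 90 °C, argon sparge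
Reagents that add atoms: none
Why: Olefin metathesis by the Chauvin mechanism: the ruthenium benzylidene exchanges onto the monosubstituted C7 vinyl group, the new alkylidene (Ru=C6) adds to the C5 methylidene group to give a ruthenacyclobutane, and cycloreversion releases the C5=C6 alkene and Ru=CH2, whose methylene leaves as ethene in the next turnover. The closest known reaction type is ring-closing metathesis of a 1,7-diene built from a vinyl group and a 1,1-disubstituted alkene next to a quaternary carbon, giving a trisubstituted cyclohexene. Ring B (C5, C6, C7, C8, C9, C10) closes as a six-membered ring through the new C5=C6 double bond, all other rings being in place. No stereocentre is formed and none is at risk, since the conditions are neutral and C4, C7, C8, C10 and C11 are not touched. The step needs site selectivity among five C=C bonds: the elemane vinyl group sits on a quaternary carbon, the isopropenyl group and the enol ether are more highly substituted, and none of them has a partner within reach of a five- to seven-membered ring, whereas the cis arrangement on the lactone holds the two reacting alkenes close. High dilution and removal of ethene should suppress dimerisation at the C7 vinyl group.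

Compound list
1 | 2,6-dimethylcyclohexanone | CC1CCCC(C)C1=O | starting material
2 | (S)-1-phenylethylamine | C[C@H](N)c1ccccc1 | starting material
3 | 2,6-dimethyl-N-[(1S)-1-phenylethyl]cyclohexan-1-imine | C[C@H](N=C1C(C)CCCC1C)c1ccccc1 | intermediate
4 | phenyl vinyl sulfone | C=CS(=O)(=O)c1ccccc1 | starting material
5 | (2R,6S)-2,6-dimethyl-N-[(1S)-1-phenylethyl]-2-[2-(phenylsulfonyl)ethyl]cyclohexan-1-imine | C[C@H](N=C1[C@@H](C)CCC[C@]1(C)CCS(=O)(=O)c1ccccc1)c1ccccc1 | intermediate
6 | (2R,6S)-2,6-dimethyl-2-[2-(phenylsulfonyl)ethyl]cyclohexan-1-one | O=C1[C@@H](C)CCC[C@]1(C)CCS(=O)(=O)c1ccccc1 | intermediate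
7 | {2-[(1R,3S)-1,3-dimethyl-2-methylidenecyclohexyl]ethyl}sulfonylbenzene | C=C1[C@@H](C)CCC[C@]1(C)CCS(=O)(=O)c1ccccc1 | intermediate
8 | 2-[(1R,3S)-1,3-dimethyl-2-methylidenecyclohexyl]acetaldehyde | O=CC[C@@]1(C)CCC[C@H](C)C1=C | intermediate
9 | acrolein | C=CC=O | starting material
10 | methyl acrylate | C=CC(=O)OC | starting material
11 | methyl 3-hydroxy-2-methylidenepent-4-enoate | C=CC(O)C(=C)C(=O)OC | intermediate
12 | methyl 3-acetoxy-2-methylidenepent-4-enoate | C=CC(OC(C)=O)C(=C)C(=O)OC | intermediate
13 | methyl (2E)-2-[(4,4,5,5-tetramethyl-1,3,2-dioxaborolan-2-yl)methyl]penta-2,4-dienoate | C=C/C=C(\CB1OC(C)(C)C(C)(C)O1)C(=O)OC | intermediate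
14 | methyl (3R,4R)-5-[(1R,3S)-1,3-dimethyl-2-methylidenecyclohexyl]-3-ethenyl-4-hydroxy-2-methylidenepentanoate | COC(=O)C(=C)[C@@H](C=C)[C@H](O)C[C@@]1(C)CCC[C@H](C)C1=C | intermediate
15 | (4R,5R)-5-{[(1R,3S)-1,3-dimethyl-2-methylidenecyclohexyl]methyl}-4-ethenyl-3-methylideneoxolan-2-one | C=C1C(=O)O[C@H](C[C@@]2(C)CCC[C@H](C)C2=C)[C@@H]1C=C | intermediate
16 | geraniol | OC/C=C(\C)CCC=C(C)C | starting material
17 | 3-methylbut-3-enoic acid | C=C(C)CC(=O)O | starting material
18 | geranyl 3-methylbut-3-enoate | C=C(C)CC(=O)OC/C=C(\C)CCC=C(C)C | intermediate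
19 | boron ketene acetal of 18 with the (4S,5S)-diazaborolidine (isopropenyl cis to O-geranyl) | C=C(C)/C=C(\OC/C=C(\C)CCC=C(C)C)OB1N(S(=O)(=O)c2cc(cc(c2)C(F)(F)F)C(F)(F)F)[C@@H](c2ccccc2)[C@H](c2ccccc2)N1S(=O)(=O)c1cc(cc(c1)C(F)(F)F)C(F)(F)F | intermediate
20 | (2R,3R)-3-ethenyl-3,7-dimethyl-2-(prop-1-en-2-yl)oct-6-enoic acid | C=C[C@@](C)(CCC=C(C)C)[C@H](C(=O)O)C(C)=C | intermediate
21 | (2R,3R)-3-ethenyl-3,7-dimethyl-2-(prop-1-en-2-yl)oct-6-en-1-ol | C=C[C@@](C)(CCC=C(C)C)[C@H](CO)C(C)=C | intermediate
22 | (2R,3R)-3-ethenyl-3,7-dimethyl-2-(prop-1-en-2-yl)oct-6-enal | C=C[C@@](C)(CCC=C(C)C)[C@H](C=O)C(C)=C | intermediate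
23 | (1R,2R,3R,6R)-3-ethenyl-3-methyl-2,6-di(prop-1-en-2-yl)cyclohexan-1-ol | C=C[C@@]1(C)CC[C@H](C(C)=C)[C@@H](O)[C@@H]1C(=C)C | intermediate
24 | O-[(1R,2R,3R,6R)-3-ethenyl-3-methyl-2,6-di(prop-1-en-2-yl)cyclohexyl] S-methyl carbonodithioate | C=C[C@@]1(C)CC[C@H](C(C)=C)[C@@H](OC(=S)SC)[C@@H]1C(=C)C | intermediate
25 | (1R,2R,4S)-1-ethenyl-1-methyl-2,4-di(prop-1-en-2-yl)cyclohexane | C=C[C@@]1(C)CC[C@H](C(C)=C)C[C@@H]1C(=C)C | intermediate
26 | 2-[(1S,3R,4R)-4-ethenyl-4-methyl-3-(prop-1-en-2-yl)cyclohexyl]prop-2-en-1-ol | C=C[C@@]1(C)CC[C@H](C(=C)CO)C[C@@H]1C(=C)C | intermediate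
27 | 2-[(1S,3R,4R)-4-ethenyl-4-methyl-3-(prop-1-en-2-yl)cyclohexyl]prop-2-enal | C=C[C@@]1(C)CC[C@H](C(=C)C=O)C[C@@H]1C(=C)C | intermediate
28 | (3R,4S,5R)-3-{[(1R,3S)-1,3-dimethyl-2-methylidenecyclohexyl]methyl}-4-ethenyl-8-[(1S,3R,4R)-4-ethenyl-4-methyl-3-(prop-1-en-2-yl)cyclohexyl]-2,6-dioxaspiro[4.5]dec-7-en-1-one | C=C[C@@]1(C)CC[C@H](C2=CO[C@@]3(CC2)C(=O)O[C@H](C[C@@]2(C)CCC[C@H](C)C2=C)[C@@H]3C=C)C[C@@H]1C(=C)C | intermediate
29 | CNP0175206.1 | C=C[C@@]1(C)CC[C@H](C2=CO[C@@]3(CC2)C(=O)O[C@@H]2C[C@@]4(C)CCC[C@H](C)C4=C[C@@H]23)C[C@@H]1C(=C)C | target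

Total step count: 18. Longest linear sequence: 10 steps (steps 9 to 18, from 16 and 17 to 29).

Steps most likely to fail

Step 18. Ruthenacyclobutane formation at the C5 methylidene group, flanked by the quaternary C10 and the tertiary C4, may be too slow. Dimerisation through the C7 vinyl group or catalyst decay would then take over.
- The fallback closes the same bond by alkylidene-mediated carbonyl olefination of a C5 ketone. It sets out from imine 3 and comes back at 29.
- Addition of 3 to nitroethylene gives the nitro imine F1, which is hydrolysed with aq AcOH to the nitro ketone F2.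
- A Nef reaction on its potassium nitronate (KOH, then KMnO4, MgSO4, 0 °C) gives the keto aldehyde F3.
- Allylboration with 13 as in step 8 gives the keto hydroxy ester F4 and, after lactonisation, the keto lactone F5.
- Cycloaddition with 27 as in step 17 gives the keto cycloadduct F6.
- One equivalent of Mo(=CHCMe2Ph)(=N-2,6-i-Pr2C6H3)[OCMe(CF3)2]2 in benzene then exchanges its alkylidene onto the C7 vinyl group. The new alkylidene olefinates the C5 ketone in an irreversible Wittig-like step to give 29.

Step 17. Self-dimerisation of the enal, slow cross-addition at the congested C11=C13 bond, or thermal migration of that bond into conjugation may erode the cycloaddition.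
- The fallback builds the dihydropyran stepwise. It sets out from 15 (with 27) and comes back at 28.
- Nucleophilic epoxidation of the electron-poor C11=C13 bond (t-BuOOLi, THF, −20 °C), from the face opposite the C7 and C8 substituents, gives the spiro-epoxy lactone F7.
- MgI2 in Et2O opens it at C13 to the iodohydrin F8.
- A Giese addition of the C13 radical (Bu3SnH, AIBN, benzene, 80 °C) to the methylene terminus of 27 gives the δ-hydroxy aldehyde F9, which is in equilibrium with its lactol.
- Dehydration (PPTS, 4 Å MS, toluene, 60 °C) gives 28.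

Step 8. The ester-deactivated boronate may add sluggishly. An uncatalysed background reaction could then erode face selectivity, or acid could promote Prins-type closure of the aldehyde onto the C5 methylidene group.
- The fallback puts the chiral controller on boron. It sets out from 12 and comes back at 14.
- Borylation of 12 with B2(OH)4 (CuCl, KOAc, as in step 7) gives the allylboronic acid F10.
- Esterification with diisopropyl L-tartrate (MgSO4, Et2O) gives the more Lewis acidic tartrate boronate F11.
- F11 adds to 8 without catalyst (4 Å MS, toluene, −78 °C to rt) through the same chair on the Si face to give 14, which is lactonised to 15 as before.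

Further compounds
F1 | step 18 | (2R,6S)-2,6-dimethyl-2-(2-nitroethyl)-N-[(1S)-1-phenylethyl]cyclohexan-1-imine | C[C@H](N=C1[C@@H](C)CCC[C@]1(C)CC[N+](=O)[O-])c1ccccc1
F2 | step 18 | (2R,6S)-2,6-dimethyl-2-(2-nitroethyl)cyclohexan-1-one | O=C1[C@@H](C)CCC[C@]1(C)CC[N+](=O)[O-]
F3 | step 18 | 2-[(1R,3S)-1,3-dimethyl-2-oxocyclohexyl]acetaldehyde | O=CC[C@@]1(C)CCC[C@H](C)C1=O
F4 | step 18 | methyl (3R,4R)-5-[(1R,3S)-1,3-dimethyl-2-oxocyclohexyl]-3-ethenyl-4-hydroxy-2-methylidenepentanoate | COC(=O)C(=C)[C@@H](C=C)[C@H](O)C[C@@]1(C)CCC[C@H](C)C1=O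
F5 | step 18 | (4R,5R)-5-{[(1R,3S)-1,3-dimethyl-2-oxocyclohexyl]methyl}-4-ethenyl-3-methylideneoxolan-2-one | C=C1C(=O)O[C@H](C[C@@]2(C)CCC[C@H](C)C2=O)[C@@H]1C=C
F6 | step 18 | C5-oxo analogue of 28 (ketone in place of the C5 methylidene group) | C=C[C@@]1(C)CC[C@H](C2=CO[C@@]3(CC2)C(=O)O[C@H](C[C@@]2(C)CCC[C@H](C)C2=O)[C@@H]3C=C)C[C@@H]1C(=C)C
F7 | step 17 | spiro-epoxy lactone from 15 (C11–O on the H7 face) | C1O[C@]12C(=O)O[C@H](C[C@@]3(C)CCC[C@H](C)C3=C)[C@@H]2C=C
F8 | step 17 | C11-hydroxy C13-iodo lactone (iodohydrin) | O[C@@]1(CI)C(=O)O[C@H](C[C@@]2(C)CCC[C@H](C)C2=C)[C@@H]1C=C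
F9 | step 17 | δ-hydroxy aldehyde (C11–OH, C13–C13' bond made, C11' epimers) | C=C[C@@]1(C)CC[C@H](C(C=O)CC[C@]2(O)C(=O)O[C@H](C[C@@]3(C)CCC[C@H](C)C3=C)[C@@H]2C=C)C[C@@H]1C(=C)C
F10 | step 8 | [(2E)-2-(methoxycarbonyl)penta-2,4-dien-1-yl]boronic acid | C=C/C=C(\CB(O)O)C(=O)OC
F11 | step 8 | diisopropyl (4R,5R)-2-[(2E)-2-(methoxycarbonyl)penta-2,4-dien-1-yl]-1,3,2-dioxaborolane-4,5-dicarboxylate | C=C/C=C(\CB1O[C@@H](C(=O)OC(C)C)[C@H](C(=O)OC(C)C)O1)C(=O)OC
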